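1. Late on, the electrophile was still falling, but by fewer points per hour. In the summer run it stood at 19.0 % after 2.00 h and 14.8 % after 3.00 h, and in the dusk run at 13.5 % after 3.00 h.

| flask | electrophile | protonated nucleophile | gas | remark | time |
|---|---|---|---|---|---|
| summer | 0.12 M | 1.5 equiv | 52 mM (held) | run made earlier |  |
| dusk | 0.19 M | 1.5 equiv | 52 mM (held) | run made earlier |  |
| flask | 0.25 M | 1.50 equiv | 52 mM (held) |  | 4.0 h |

| run | time / h | electrophile / % | target / % |
|---|---|---|---|
| summer | 0.417 | 63.4 | 9.1 |
| summer | 1.00 | 35.9 | 20.6 |
| summer | 2.00 | 19.0 | 28.7 |
| summer | 3.00 | 14.8 | 29.8 |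
| dusk | 0.250 | 75.7 | 6.1 |
| dusk | 0.667 | 49.7 | 14.7 |
| dusk | 1.33 | 28.7 | 23.5 |
| dusk | 3.00 | 13.5 | 29.9 |

(readings scatter by 0.3 percentage points)

- at the start none of free base is dissolved
- steps thought possible: electrophile + nucleophile -> acid set free + target; nucleophile + acid set free <-> protonated nucleophile; acid set free + free base <-> salt of the base; electrophile <-> dormant form; nucleophile + target -> over-reaction product; gas <-> free base
- what has gone from electrophile into another species counts as reacted, even if it can come back
- the earlier runs do not show how much of nucleophile is bound; that part of a forecast is a guess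

- part of the electrophile that has reacted at 4.0 h
- share of the unused nucleophile that is free and not bound as protonated nucleophile, at 4.0 h

2. My bench rule was pseudo-first-order loss, with k = −ln(fraction of electrophile left)/t. The first readings gave k = 1.09 h⁻¹ in the summer run and 1.11 h⁻¹ in the dusk run. The charges differed by a factor of 1.58, but the two k values by 1.02, so I took the early loss as first order in the electrophile's own concentration.

3. The rule broke down late. In the summer run, k predicted 3.80 % left at 3.00 h, while the reading, 14.8 %, was 3.89 times that.

4. I therefore defined the tail constant λ, the first-order fall of the electrophile between the last two summer readings: 0.250 h⁻¹.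

5. Carrying the dusk reading, from the nearest charge, on to 4.0 h with λ left 10.5 %, so I reckoned c = 89.5 %. For fr the earlier runs offered no reckoning, and I committed to no number.

6. The forecast, 0.98 percentage points below my c, gave c = 88.5 % (85.5 % to 91 %) and fr = 12 % (3 % to 40 %), saying: “The free fraction is a guess”.

The flask gave c = 88.5 % and fr = 62.9 %.

    electrophile + nucleophile → acid set free + target (k = 0.00193 M⁻¹ s⁻¹)
    nucleophile + acid set free ⇌ protonated nucleophile, settled at all times (K = 175 M⁻¹)
    acid set free + free base ⇌ salt of the base, settled at all times (K = 4150 M⁻¹)
    electrophile ⇌ dormant form (K = 1.70, k = 2.51 × 10⁻⁴ s⁻¹)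
    nucleophile + target → over-reaction product (k = 9.49 × 10⁻⁴ M⁻¹ s⁻¹)
    gas ⇌ free base, rate k6*(csat - [free base]) (kL = 8.28 × 10⁻⁴ s⁻¹)

The relaxation half-life of the electrophile and dormant form by their interconversion alone, both ways together, 0.483 h, was short against 4.0 h. Applied once more in this flask, λ took the 20.6 % of electrophile present at 2.00 h to 12.5 % at 4.00 h, where the flask held 11.5 %.

The earlier runs and the new flask come from a simulation from invented constants, noise included.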